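Numbering: ring A = C1 (quaternary), C2 (CH2), C3 (CHOMe), C4=C5, C6 (C=O). The side chain is C8 (CHMe) and C7 (ArCH–O7H). The allyl group is C9–C10=C11.
Enabling feature: O7–C7–C8–C1–C9 is a homoallylic alcohol once C1=C9 is an alkene, and the C6 carbonyl flanks quaternary C1. C1 can therefore be made by closing a temporary tetrahydropyran (ring B: O7, C7, C8, C1, C9, C10) onto that alkene while a carbinol-ring carbon (C2) moves from C6 to C1.
Cuts, in retrosynthetic order: C10=C11 (lactol methylenation, which also reopens ring B); C3–OMe with C4=C5 (from a C3=C4 alkene); O7–C10, C9–C10 and C1–C2 together (Prins–pinacol step); C1–C6 (vinylmetal plus cyclopent-3-enone); C1–C9 (alkyne homologation); C7–C8 (aldol).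
Forward: the chain C7–C8–C1–C9 is built first and the five-membered carbinol ring is attached. Ring B then closes while the five-membered ring grows into ring A in one operation, ring A is oxidised, and ring B is opened last.
Stereochemistry: C7 and C8 come from an (R)-benzyloxazolidinone syn aldol. C1 comes from the chair of ring B, whose axial C8 methyl sends C2 to the opposite face. C3 comes from anti addition of PhSe+ and MeOH across C3=C4 of the spirocycle.

Key step: step 9

Assumption: the acetal carbon C10 is drawn with its methoxy group equatorial throughout; either anomer serves, because C10 stops being stereogenic at the end.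

Step 1
Reactants: 1 (R)-4-benzyl-3-propanoyl-1,3-oxazolidin-2-one; 2 3,4,5-trimethoxybenzaldehyde
Product: 4 (R)-4-benzyl-3-[(2R,3R)-3-hydroxy-2-methyl-3-(3,4,5-trimethoxyphenyl)propanoyl]-1,3-oxazolidin-2-one, via (Z)-boron enolate 3 (not isolated)
Conditions: Bu2BOTf, Et3N, CH2Cl2, −78 to 0 °C; 2, −78 to 0 °C; H2O2, MeOH, pH 7 buffer, 0 °C
Reagents that add atoms: none
Why: Evans syn aldol, in which the (Z)-boron enolate reacts through a closed chair on the enolate face left open by the benzyl group of the (R)-auxiliary, which should set C8 and C7 (2R,3R in 4) in the syn relationship of the target.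

Step 2
Reactants: 4 syn aldol adduct
Product: 5 (2R,3R)-3-hydroxy-N-methoxy-N,2-dimethyl-3-(3,4,5-trimethoxyphenyl)propanamide
Conditions: MeONHMe·HCl, AlMe3, CH2Cl2, −15 °C to rt; aqueous HCl work-up
Reagents that add atoms: N,O-dimethylhydroxylamine hydrochloride, CNOC.Cl
Why: Aluminium amide transamination of an N-acyloxazolidinone (Weinreb amide formation), assisted by the free β-hydroxyl, releases the auxiliary without touching C7 or C8.

Step 3
Reactants: 5 hydroxy Weinreb amide
Product: 6 (2R,3R)-3-{[tert-butyl(dimethyl)silyl]oxy}-N-methoxy-N,2-dimethyl-3-(3,4,5-trimethoxyphenyl)propanamide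
Conditions: TBSOTf, 2,6-lutidine, CH2Cl2, 0 °C
Reagents that add atoms: tert-butyldimethylsilyl triflate, CC(C)(C)[Si](C)(C)OS(=O)(=O)C(F)(F)F
Why: Routine silyl triflate protection of a hindered benzylic alcohol, the bulky silyl group being chosen because it resists the O-to-C 1,4-silyl shift that smaller silyl groups could undergo at the later vinyllithium stage.

Step 4
Reactants: 6 silylated Weinreb amide
Product: 8 tert-butyl(dimethyl){[(1R,2S)-2-methyl-1-(3,4,5-trimethoxyphenyl)but-3-yn-1-yl]oxy}silane, via aldehyde 7 (not isolated)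
Conditions: i-Bu2AlH, CH2Cl2, −78 °C; then MeOH, K2CO3, MeC(O)C(N2)P(O)(OMe)2, −78 °C to rt; aqueous potassium sodium tartrate
Reagents that add atoms: dimethyl (1-diazo-2-oxopropyl)phosphonate, COP(=O)(OC)C(=[N+]=[N-])C(C)=O
Why: Weinreb amide reduction stops at the chelated hemiaminal, and the telescoped Ohira–Bestmann homologation of the unisolated aldehyde adds C9 under carbonate conditions that normally leave α-methyl β-silyloxy aldehydes unepimerised.

Step 5
Reactants: 8 terminal alkyne
Product: 10 tert-butyl{[(1R,2R)-3-iodo-2-methyl-1-(3,4,5-trimethoxyphenyl)but-3-en-1-yl]oxy}dimethylsilane, via α-vinylalane 9 (not isolated)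
Conditions: i-Bu2AlH, Ni(dppp)Cl2 (3 mol %), THF, rt; then NIS, 0 °C
Reagents that add atoms: N-iodosuccinimide, O=C1CCC(=O)N1I
Why: Nickel-catalysed α-selective (Markovnikov) hydroalumination of a terminal alkyne followed by iodinolysis of the C–Al bond is a known route to 2-iodoalk-1-enes and avoids the acidic media of direct hydroiodination, which the electron-rich benzylic silyl ether would not tolerate.

Step 6
Reactants: 10 2-iodoalkene; 11 cyclopent-3-en-1-one
Product: 14 1-[(3S,4R)-4-{[tert-butyl(dimethyl)silyl]oxy}-3-methyl-4-(3,4,5-trimethoxyphenyl)but-1-en-2-yl]cyclopent-3-en-1-ol, via vinyllithium 12 (not isolated), via vinylcerium dichloride 13 (not isolated)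
Conditions: t-BuLi (2.1 equiv), Et2O, −78 °C; CeCl3, THF, −78 °C; 11, −78 °C; aqueous NH4Cl
Reagents that add atoms: none
Why: Iodine–lithium exchange and organocerium 1,2-addition, the weakly basic cerium reagent being expected to add to the easily enolised ketone faster than it deprotonates it, form C1–C6, and C6 is not stereogenic because the two ring arms are identical.

Step 7
Reactants: 14 silyl ether carbinol
Product: 15 1-[(3S,4R)-4-hydroxy-3-methyl-4-(3,4,5-trimethoxyphenyl)but-1-en-2-yl]cyclopent-3-en-1-ol
Conditions: Bu4NF, THF, 0 °C to rt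
Reagents that add atoms: none
Why: Fluoride desilylation under basic conditions, which leave the acid-sensitive tertiary allylic carbinol and both alkenes untouched.

Step 8
Reactants: 15 diol
Product: 16 bis(trimethylsilyl) ether of 15 (Me3SiO on C7 and on C6)
Conditions: 1-(trimethylsilyl)imidazole, CH2Cl2, rt; filtration through Et3N-deactivated silica
Reagents that add atoms: 1-(trimethylsilyl)imidazole, C[Si](C)(C)n1ccnc1
Why: Exhaustive silylation with a neutral donor strong enough for tertiary alcohols shields O6 from formylation and ionisation and turns O7 into a silyl ether that exchanges with orthoesters under silyl triflate catalysis in an aprotic medium.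

Step 9
Reactants: 16 bis(trimethylsilyl) ether; 17 trimethyl orthoformate
Product: 20 (1S,2R,4S,6S)-4-methoxy-1-methyl-2-(3,4,5-trimethoxyphenyl)-3-oxaspiro[5.5]undec-9-en-7-one, via mixed orthoformate 18 (not isolated), via dioxacarbenium triflate 19 (not isolated)
Conditions: 17 (1.2 equiv), TMSOTf (0.3 equiv), 2,6-di-tert-butyl-4-methylpyridine, 4 Å molecular sieves, CH2Cl2, −78 to −40 °C; Et3N quench
Reagents that add atoms: none
Why: Proposed new method: TMSOTf ionises 17 to the dimethoxycarbenium ion, the less hindered secondary O7 silyl ether captures it (O7–C10) to give 18, and a second ionisation gives the (E)-dioxacarbenium ion 19, an electrophile of the class that alkylates allylsilanes and so should be within reach of a tethered 1,1-disubstituted alkene of similar nucleophilicity. C9 attacks C10 in a 6-endo-trig closure of ring B through a chair, the charge arrives at tertiary C1, and the aligned C6–C2 bond shifts to C1 while the C6 silyl ether collapses to the ketone and returns Me3Si+, so ring A arises by five-to-six ring enlargement (1,2-alkyl shift) rather than by a closure of its own and the acid stays catalytic. The closest known reaction type is the Prins–pinacol spiroannulation of 1-(4-hydroxybut-1-en-2-yl)cycloalkanols and their silyl ethers with aldehydes or acetals, and only the formate oxidation level of the cation is new. C1 is controlled by the chair, in which the aryl group is equatorial and the C8 methyl axial (this also turns C8–H toward the bulky carbinol carbon and relieves allylic strain), so the lobe of the C1 cation on the methyl side is blocked and C2 arrives on the opposite, axial face, trans to the methyl, as the target requires. C10 follows from the (E) geometry of 19 (methoxy equatorial) and is erased later. The step needs O7 to react before O6, which the secondary against tertiary silyl ether secures, and it needs cyclisation to outrun loss of methyl formate from benzylic C7 and 2-oxonia-Cope scrambling, which the low temperature, the buffered aprotic medium and the irreversible shift should secure, while C2 and C5 are equivalent, so migration of either gives 20.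

Step 10
Reactants: 20 spiro β,γ-enone acetal
Product: 23 (1S,2R,4S,6S,10R)-4,10-dimethoxy-1-methyl-2-(3,4,5-trimethoxyphenyl)-3-oxaspiro[5.5]undec-8-en-7-one, via methoxy selenide 21 (not isolated), via selenoxide 22 (not isolated)
Conditions: N-(phenylselanyl)phthalimide, camphorsulfonic acid (cat), MeOH–CH2Cl2, −40 to 0 °C; then pyridine, 30% H2O2, 0 °C to rt
Reagents that add atoms: methanol, CO
Why: Anti methoxyselenenylation followed by selenoxide syn elimination is the known way from β,γ-unsaturated carbonyl compounds to γ-alkoxy enones; the spirocycle should react through the ring A half-chair that keeps branched C8 axial (the alternative presses the C8 methyl against the C6 carbonyl oxygen), so the seleniranium ion sits on the face away from C8, methanol opens it trans-diaxially (Fürst–Plattner rule) at C3, the alkene carbon farther from the carbonyl, on the C8 face (3R in target numbering), and the selenoxide eliminates toward the acidic C5–H and away from the methoxy-bearing carbon.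

Step 11
Reactants: 23 methoxy enone acetal
Product: 24 lactol (1S,2R,6S,10R)-4-hydroxy-10-methoxy-1-methyl-2-(3,4,5-trimethoxyphenyl)-3-oxaspiro[5.5]undec-8-en-7-one (anomeric mixture)
Conditions: 1 M HCl, THF, rt
Reagents that add atoms: water, O
Why: Acid hydrolysis of a methyl pyranoside acetal with no oxygen on the neighbouring carbon is fast and should be complete well before the benzylic C7–O bond or the electron-poor allylic methyl ether at C3 can ionise.

Step 12
Reactants: 24 lactol
Product: 26 megaphone (4R,6R)-6-[(1R,2S)-1-hydroxy-1-(3,4,5-trimethoxyphenyl)propan-2-yl]-4-methoxy-6-(prop-2-en-1-yl)cyclohex-2-en-1-one, via hydroxy aldehyde 25 (not isolated)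
Conditions: Ph3PCH3Br, KN(SiMe3)2, THF, 0 °C; then 24 (ylide 2.2 equiv), −78 to 0 °C
Reagents that add atoms: methyltriphenylphosphonium bromide, C[P+](c1ccccc1)(c1ccccc1)c1ccccc1.[Br-]
Why: Wittig methylenation of a lactol through its open tautomer, in which the aldehyde should react far faster than the C6 enone carbonyl crowded by quaternary C1, completes the allyl group and leaves O7 as the free hydroxyl.

Compound list
1 | (R)-4-benzyl-3-propanoyl-1,3-oxazolidin-2-one | CCC(=O)N1[C@H](Cc2ccccc2)COC1=O | starting material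
2 | 3,4,5-trimethoxybenzaldehyde | COc1cc(C=O)cc(OC)c1OC | starting material
3 | (Z)-dibutylboron enolate of 1 | C/C=C(\OB(CCCC)CCCC)N1[C@H](Cc2ccccc2)COC1=O | intermediate
4 | (R)-4-benzyl-3-[(2R,3R)-3-hydroxy-2-methyl-3-(3,4,5-trimethoxyphenyl)propanoyl]-1,3-oxazolidin-2-one | O=C([C@H](C)[C@@H](O)c1cc(OC)c(OC)c(OC)c1)N1[C@H](Cc2ccccc2)COC1=O | intermediate
5 | (2R,3R)-3-hydroxy-N-methoxy-N,2-dimethyl-3-(3,4,5-trimethoxyphenyl)propanamide | CON(C)C(=O)[C@H](C)[C@@H](O)c1cc(OC)c(OC)c(OC)c1 | intermediate
6 | (2R,3R)-3-{[tert-butyl(dimethyl)silyl]oxy}-N-methoxy-N,2-dimethyl-3-(3,4,5-trimethoxyphenyl)propanamide | CON(C)C(=O)[C@H](C)[C@@H](O[Si](C)(C)C(C)(C)C)c1cc(OC)c(OC)c(OC)c1 | intermediate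
7 | (2R,3R)-3-{[tert-butyl(dimethyl)silyl]oxy}-2-methyl-3-(3,4,5-trimethoxyphenyl)propanal | O=C[C@H](C)[C@@H](O[Si](C)(C)C(C)(C)C)c1cc(OC)c(OC)c(OC)c1 | intermediate
8 | tert-butyl(dimethyl){[(1R,2S)-2-methyl-1-(3,4,5-trimethoxyphenyl)but-3-yn-1-yl]oxy}silane | C#C[C@H](C)[C@@H](O[Si](C)(C)C(C)(C)C)c1cc(OC)c(OC)c(OC)c1 | intermediate
9 | diisobutyl(alk-1-en-2-yl)alane from 8 (Al on C1, C7 and C8 unchanged) | C=C([Al](CC(C)C)CC(C)C)[C@H](C)[C@@H](O[Si](C)(C)C(C)(C)C)c1cc(OC)c(OC)c(OC)c1 | intermediate
10 | tert-butyl{[(1R,2R)-3-iodo-2-methyl-1-(3,4,5-trimethoxyphenyl)but-3-en-1-yl]oxy}dimethylsilane | C=C(I)[C@H](C)[C@@H](O[Si](C)(C)C(C)(C)C)c1cc(OC)c(OC)c(OC)c1 | intermediate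
11 | cyclopent-3-en-1-one | O=C1CC=CC1 | starting material
12 | vinyllithium from 10 (Li on C1) | [Li]C(=C)[C@H](C)[C@@H](O[Si](C)(C)C(C)(C)C)c1cc(OC)c(OC)c(OC)c1 | intermediate
13 | vinylcerium dichloride from 12 (Ce on C1) | Cl[Ce](Cl)C(=C)[C@H](C)[C@@H](O[Si](C)(C)C(C)(C)C)c1cc(OC)c(OC)c(OC)c1 | intermediate
14 | 1-[(3S,4R)-4-{[tert-butyl(dimethyl)silyl]oxy}-3-methyl-4-(3,4,5-trimethoxyphenyl)but-1-en-2-yl]cyclopent-3-en-1-ol | C=C([C@H](C)[C@@H](O[Si](C)(C)C(C)(C)C)c1cc(OC)c(OC)c(OC)c1)C1(O)CC=CC1 | intermediate
15 | 1-[(3S,4R)-4-hydroxy-3-methyl-4-(3,4,5-trimethoxyphenyl)but-1-en-2-yl]cyclopent-3-en-1-ol | C=C([C@H](C)[C@@H](O)c1cc(OC)c(OC)c(OC)c1)C1(O)CC=CC1 | intermediate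
16 | bis(trimethylsilyl) ether of 15 | C=C([C@H](C)[C@@H](O[Si](C)(C)C)c1cc(OC)c(OC)c(OC)c1)C1(O[Si](C)(C)C)CC=CC1 | intermediate
17 | trimethyl orthoformate | COC(OC)OC | starting material
18 | mixed orthoformate (O7–CH(OMe)2, O6–SiMe3) | C=C([C@H](C)[C@@H](OC(OC)OC)c1cc(OC)c(OC)c(OC)c1)C1(O[Si](C)(C)C)CC=CC1 | intermediate
19 | (E)-dioxacarbenium triflate (O7=C10H–OMe cation, O6–SiMe3) | C=C([C@H](C)[C@@H]([O+]=COC)c1cc(OC)c(OC)c(OC)c1)C1(O[Si](C)(C)C)CC=CC1.[O-]S(=O)(=O)C(F)(F)F | intermediate
20 | (1S,2R,4S,6S)-4-methoxy-1-methyl-2-(3,4,5-trimethoxyphenyl)-3-oxaspiro[5.5]undec-9-en-7-one | CO[C@@H]1C[C@@]2(CC=CCC2=O)[C@H](C)[C@H](c3cc(OC)c(OC)c(OC)c3)O1 | intermediate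
21 | methoxy selenide (C3–OMe on the C8 face, C4–SePh trans to it) | CO[C@@H]1C[C@@]2(C[C@@H](OC)[C@H]([Se]c3ccccc3)CC2=O)[C@H](C)[C@H](c3cc(OC)c(OC)c(OC)c3)O1 | intermediate
22 | selenoxide of 21 | CO[C@@H]1C[C@@]2(C[C@@H](OC)[C@H]([Se](=O)c3ccccc3)CC2=O)[C@H](C)[C@H](c3cc(OC)c(OC)c(OC)c3)O1 | intermediate
23 | (1S,2R,4S,6S,10R)-4,10-dimethoxy-1-methyl-2-(3,4,5-trimethoxyphenyl)-3-oxaspiro[5.5]undec-8-en-7-one | CO[C@@H]1C[C@@]2(C[C@@H](OC)C=CC2=O)[C@H](C)[C@H](c3cc(OC)c(OC)c(OC)c3)O1 | intermediate
24 | lactol, (1S,2R,6S,10R)-4-hydroxy-10-methoxy-1-methyl-2-(3,4,5-trimethoxyphenyl)-3-oxaspiro[5.5]undec-8-en-7-one, both anomers | OC1C[C@@]2(C[C@@H](OC)C=CC2=O)[C@H](C)[C@H](c3cc(OC)c(OC)c(OC)c3)O1 | intermediate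
25 | open hydroxy aldehyde tautomer of 24 | O=CC[C@]1([C@H](C)[C@@H](O)c2cc(OC)c(OC)c(OC)c2)C[C@@H](OC)C=CC1=O | intermediate
26 | megaphone | C=CC[C@]1([C@H](C)[C@@H](O)c2cc(OC)c(OC)c(OC)c2)C[C@@H](OC)C=CC1=O | target

Total step count: 12. Longest linear sequence: 12 steps (from 1 and 2; 11 and 17 enter as purchased partners).

Steps most likely to fail

Step 9. The dioxacarbenium ion is a far weaker electrophile than an ordinary oxocarbenium ion, so several processes may overtake C9–C10 bond formation:
- heterolysis of the activated benzylic C7–O bond with loss of methyl formate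
- 2-oxonia-Cope scrambling of C7 and C8
- ionisation at tertiary allylic C6
- ketalisation of the new carbonyl group

The fallback keeps the same bond changes but lowers the cation to the aldehyde oxidation level, where acetal-initiated Prins–pinacol annulation is known chemistry. It sets out from 16. Bromoacetaldehyde dimethyl acetal and TMSOTf (or SnCl4) in CH2Cl2 at −78 °C should lead, through the mixed bromoacetal F1, to the bromomethyl spiro ketone F2, in which C11 has arrived together with C10. The conditions of step 10 then pass through the methoxy selenide F3 and the selenoxide F4 to the bromomethyl methoxy enone F5. A Boord-type reductive β-elimination (Zn dust, NaI, EtOH, reflux) opens ring B and releases the allyl group and the O7 hydroxyl at once. The sequence comes back to the route at 26, so steps 11 and 12 are not needed.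

Step 10. The energy gap between the two ring A half-chairs may be too small, which would mean poor facial selectivity at C3. Methanol may also attack C4, or the acid may move the C3=C4 alkene into conjugation before selenium adds. The fallback sets C3 by hydride delivery instead of by C–O bond formation. It sets out from 20.
- m-CPBA (NaHCO3, CH2Cl2, 0 °C) should give the epoxide F6.
- Et3N opens F6 by an E1cB process to the 3-epi carbinol F7, whose C3 configuration does not matter.
- Dess–Martin periodinane gives the enedione F8.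
- Corey–Bakshi–Shibata reduction ((S)-2-methyl-oxazaborolidine, catecholborane, toluene, −78 °C) at the less hindered C3 carbonyl delivers hydride to the face away from C8, in line with the substrate bias, and gives the 3R carbinol F9.
- O-methylation (MeI, Ag2O) comes back to the route at 23.

Step 12. Slow opening of the heavily substituted lactol may leave the basic ylide time to deprotonate C3–H, eroding the C3 configuration or deconjugating the enone, or to attack the enone itself. The fallback homologates under carbonate instead of ylide basicity. It sets out from 24. Dimethyl (1-diazo-2-oxopropyl)phosphonate with K2CO3 in MeOH should give the propargyl ketone F10. Semihydrogenation (H2, Pd/CaCO3 poisoned with Pb(OAc)2, quinoline, EtOAc) of the terminal alkyne, which is reduced faster than the conjugated ring alkene, comes back to the route at 26.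

Further compounds
F1 | step 9 | mixed bromoacetal (O7–CH(OMe)CH2Br, O6–SiMe3) | C=C([C@H](C)[C@@H](OC(CBr)OC)c1cc(OC)c(OC)c(OC)c1)C1(O[Si](C)(C)C)CC=CC1
F2 | step 9 | bromomethyl spiro ketone (CH2Br equatorial on C10) | BrC[C@@H]1C[C@@]2(CC=CCC2=O)[C@H](C)[C@H](c3cc(OC)c(OC)c(OC)c3)O1
F3 | step 9 | methoxy selenide of the bromomethyl series | BrC[C@@H]1C[C@@]2(C[C@@H](OC)[C@H]([Se]c3ccccc3)CC2=O)[C@H](C)[C@H](c3cc(OC)c(OC)c(OC)c3)O1
F4 | step 9 | selenoxide of the bromomethyl series | BrC[C@@H]1C[C@@]2(C[C@@H](OC)[C@H]([Se](=O)c3ccccc3)CC2=O)[C@H](C)[C@H](c3cc(OC)c(OC)c(OC)c3)O1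
F5 | step 9 | bromomethyl methoxy enone | BrC[C@@H]1C[C@@]2(C[C@@H](OC)C=CC2=O)[C@H](C)[C@H](c3cc(OC)c(OC)c(OC)c3)O1
F6 | step 10 | C3–C4 epoxide of 20 (oxygen on the face away from C8) | CO[C@@H]1C[C@@]2(C[C@@H]3O[C@@H]3CC2=O)[C@H](C)[C@H](c3cc(OC)c(OC)c(OC)c3)O1
F7 | step 10 | 3-epi carbinol (3S γ-hydroxy enone) | CO[C@@H]1C[C@@]2(C[C@H](O)C=CC2=O)[C@H](C)[C@H](c3cc(OC)c(OC)c(OC)c3)O1
F8 | step 10 | enedione (C3 and C6 carbonyls) | CO[C@@H]1C[C@@]2(CC(=O)C=CC2=O)[C@H](C)[C@H](c3cc(OC)c(OC)c(OC)c3)O1
F9 | step 10 | 3R carbinol (γ-hydroxy enone) | CO[C@@H]1C[C@@]2(C[C@@H](O)C=CC2=O)[C@H](C)[C@H](c3cc(OC)c(OC)c(OC)c3)O1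
F10 | step 12 | propargyl ketone (C10≡C11 in place of the alkene of 26) | C#CC[C@]1([C@H](C)[C@@H](O)c2cc(OC)c(OC)c(OC)c2)C[C@@H](OC)C=CC1=O
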